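**Direct plan and its weak points**

A direct plan would take 3,4,5-tris(benzyloxy)phenol A1 and C-acetylate it next to the hydroxyl under acidic mixed-anhydride conditions to the 2-hydroxyacetophenone A2.
Ketone A2 would then be condensed with the aldehyde A3, which is 4-(benzyloxy)benzaldehyde, to the 2'-hydroxychalcone A4.
Alkaline hydrogen peroxide would have to close and oxidise ring C to the tetra-O-benzyl flavonol A5, which would be sulfated at the 3-hydroxyl to the sodium sulfate salt A6, debenzylated by hydrogenolysis and acidified.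
The weakest point would be the oxidative ring closure of A4 to A5: a chalcone with an alkoxy group beside the carbonyl (the future C5 oxygen) would be expected to close largely in the five-membered (aurone) sense, and the step must repair at C3 an oxidation level that the aldol step between A2 and A3 set too low.
Also weak would be the acid-promoted C-acetylation of A1: a strongly acidic acylating medium meets three electron-rich benzyl ethers, O- and C-acylation compete, and only two carbons arrive, so ring B and the C3 oxygen each cost a further step.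

**Retrosynthetic overview of the new route**

The target is traced back to a neutral 2,2,2-trichloroethyl sulfate diester of a flavonol whose ring A carries benzyl ethers and whose ring B carries a 4-methoxybenzyl ether; one reductive operation removes all five masks.
Key disconnection: the neighbouring ring A carbons C4a and C8a, which bear the acyl carbon C4 and the ether oxygen O1 and are flanked by the C5 oxygen, become the triple bond of 3,4,5-tris(benzyloxy)benzyne. Every other atom of ring C and ring B comes from one open-chain acid, HO–C(=O)–CH2–O–C(=O)–Ar, read as O1–C4–C3–O3–C2–ring B.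
Order of events: rings A and B are bought. The aryne inserts into the HO–C bond of the acid (C8a–O1 and C4a–C4 at once), the aroyl group moves from O3 to C3 (C2–C3), and O1 closes ring C on C2 with loss of water.
Consequences: C3 arrives with its oxygen at the final oxidation level, so there is no chalcone, no oxidative ring closure and no aurone pathway. The acyl group is put on ring A under fluoride, so the benzyl ethers never meet an acidic acylating medium.

Key step: step 5

Assumption (chemistry): the target is wanted as the free hydrogen sulfate as drawn; since the free acid is expected to be less stable than its salts, it is liberated from the ammonium salt only in the last operation and kept cold.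

**Route**

Step 1
Reactants: 1 3,4,5-tris(benzyloxy)benzaldehyde
Product: 3 3,4,5-tris(benzyloxy)phenol, via 3,4,5-tris(benzyloxy)phenyl formate 2 (not isolated)
Conditions: mCPBA, CH2Cl2, 0 °C → rt; aq. Na2S2O3/NaHCO3 wash; then K2CO3 (cat.), MeOH, rt
Reagents that add atoms: 3-chloroperoxybenzoic acid, O=C(OO)c1cccc(Cl)c1
Why: Baeyer–Villiger (Dakin-type) oxidation, in which the electron-rich aryl group migrates in preference to hydride to give the formate, followed by catalytic methanolysis that frees the phenol without touching the benzyl ethers.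

Step 2
Reactants: 3 3,4,5-tris(benzyloxy)phenol
Product: 4 2-bromo-3,4,5-tris(benzyloxy)phenol
Conditions: NBS (1.0 equiv), CH2Cl2/MeCN, −40 → 0 °C, dark
Reagents that add atoms: N-bromosuccinimide, O=C1CCC(=O)N1Br
Why: Electrophilic aromatic bromination directed by the free hydroxyl to one of the two symmetry-equivalent ortho positions, the only unsubstituted ring carbons, so that one equivalent of reagent at low temperature should give a single monobromide.

Step 3
Reactants: 4 2-bromo-3,4,5-tris(benzyloxy)phenol
Product: 7 3,4,5-tris(benzyloxy)-2-(trimethylsilyl)phenyl trifluoromethanesulfonate, via [2-bromo-3,4,5-tris(benzyloxy)phenoxy]trimethylsilane 5 (not isolated), via lithium 3,4,5-tris(benzyloxy)-2-(trimethylsilyl)phenolate 6 (not isolated)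
Conditions: HMDS, THF, reflux, then evaporation; n-BuLi, THF, −100 °C; Tf2O, −100 °C → rt
Reagents that add atoms: hexamethyldisilazane, C[Si](C)(C)N[Si](C)(C)C; trifluoromethanesulfonic anhydride, O=S(=O)(OS(=O)(=O)C(F)(F)F)C(F)(F)F
Why: Bromine–lithium exchange on the O-silylated bromophenol, faster at −100 °C than deprotonation of the benzylic ether positions, triggers a retro-Brook 1,3-shift of silicon from oxygen to carbon, and the lithium phenolate so formed is trapped as its triflate, the standard one-flask entry to 2-(trimethylsilyl)aryl triflates.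

Step 4
Reactants: 8 4-[(4-methoxybenzyl)oxy]benzoic acid; 9 glycolic acid (2-hydroxyacetic acid)
Product: 11 2-({4-[(4-methoxybenzyl)oxy]benzoyl}oxy)acetic acid, via 4-[(4-methoxybenzyl)oxy]benzoyl chloride 10 (not isolated)
Conditions: 1-chloro-N,N,2-trimethylprop-1-en-1-amine, CH2Cl2, 0 °C → rt; then glycolic acid (2 equiv), pyridine/THF, 0 °C → rt; cold dilute citric acid work-up
Reagents that add atoms: none
Why: Acylation of the hydroxyl group of glycolic acid by an acid chloride that is made under neutral conditions, so that the acid-labile 4-methoxybenzyl ether survives, should give the O-aroyl acid, since any mixed anhydride formed at the carboxyl group passes its aroyl group to the neighbouring hydroxyl or is hydrolysed on work-up.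

Step 5
Reactants: 7 3,4,5-tris(benzyloxy)-2-(trimethylsilyl)phenyl trifluoromethanesulfonate; 11 2-({4-[(4-methoxybenzyl)oxy]benzoyl}oxy)acetic acid
Product: 15 5,6,7-tris(benzyloxy)-3-hydroxy-2-{4-[(4-methoxybenzyl)oxy]phenyl}-4H-chromen-4-one, via 3,4,5-tris(benzyloxy)benzyne 12 (not isolated), via aroyloxymethyl ketone 13 (not isolated), via hydroxy diketone 14 (not isolated)
Conditions: CsF (4 equiv), THF, 125 °C, sealed tube, argon; then Cs2CO3 (3 equiv), DMF, 80 °C, same vessel; AcOH quench
Reagents that add atoms: none
Why: Fluoride removes the silyl group of 7 and triflate leaves, giving aryne 12, whose triple bond is distorted by the flanking benzyloxy group so that the carboxylate of 11 adds at the remote aryne carbon (the future C8a) and the aryl anion sits on the carbon beside the benzyloxy group (the future C4a), where it is stabilised inductively; this anion attacks the adjacent ester carbonyl through a four-membered transition state and the benzoxete alkoxide opens to the phenoxide of ketone 13, a net insertion of the aryne into the C–O bond of the acid that makes the C8a–O1 and C4a–C4 bonds in one event. The closest known reaction types are the fluoride-induced insertion of arynes into the C–O bond of carboxylic acids to give ortho-hydroxyaryl ketones and the Baker–Venkataraman acyl transfer by which 2-hydroxy-ω-aroyloxyacetophenones are turned into flavonols. With added carbonate the phenoxide takes over the aroyl group, the ketone enolate takes it back on carbon (C2–C3 bond, diketone 14), and the phenoxide then closes ring C by 6-exo-trig addition to the ring B carbonyl followed by E1cB loss of water. No stereocentre remains in the product, because the single carbinol carbon of 14 becomes the sp2 carbon C3. The selectivity needed is regiochemical (oxygen at C8a and acyl at C4a, not the reverse) and chemoselective (acyl transfer within the four-membered array in preference to protonation of the aryl anion or attack on the distant aroyl carbonyl); the first is secured by the benzyloxy substituent next to the triple bond, the second by the aprotic medium, the high temperature and the proximity of the ester carbonyl.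

Step 6
Reactants: 15 5,6,7-tris(benzyloxy)-3-hydroxy-2-{4-[(4-methoxybenzyl)oxy]phenyl}-4H-chromen-4-one
Product: 16 5,6,7-tris(benzyloxy)-2-{4-[(4-methoxybenzyl)oxy]phenyl}-4-oxo-4H-chromen-3-yl 2,2,2-trichloroethyl sulfate
Conditions: Cl3CCH2OSO2Cl, Et3N, DMAP (cat.), THF, 0 °C → rt
Reagents that add atoms: 2,2,2-trichloroethyl chlorosulfate, O=S(=O)(Cl)OCC(Cl)(Cl)Cl
Why: Sulfonylation of the acidic enolic 3-hydroxyl, the only free hydroxyl of 15, by a chlorosulfate ester under nucleophilic catalysis should give a neutral sulfate diester that can be purified on silica gel and carries the sulfate in a form stable to handling.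

Step 7
Reactants: 16 5,6,7-tris(benzyloxy)-2-{4-[(4-methoxybenzyl)oxy]phenyl}-4-oxo-4H-chromen-3-yl 2,2,2-trichloroethyl sulfate
Product: 18 5,6,7-trihydroxy-2-(4-hydroxyphenyl)-4-oxo-4H-chromen-3-yl hydrogen sulfate, via ammonium sulfate salt 17 (not isolated)
Conditions: 10% Pd/C, HCO2NH4, MeOH/THF, rt, argon; filtration under argon; then sulfonic acid cation-exchange resin (H+ form), H2O/MeOH, 0 °C, immediate freeze-drying
Reagents that add atoms: none
Why: Catalytic transfer hydrogenolysis should cleave the three benzyl ethers and the 4-methoxybenzyl ether and, by reductive fragmentation of the trichloroethyl group, release the sulfate monoester as its ammonium salt in a buffered medium that leaves the monoester and the C2=C3 bond of the chromone intact, and cold proton exchange on the resin then gives the free hydrogen sulfate without contact with mineral acid.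

**Compound list**

1 | 3,4,5-tris(benzyloxy)benzaldehyde | O=Cc1cc(OCc2ccccc2)c(OCc2ccccc2)c(OCc2ccccc2)c1 | starting material
2 | 3,4,5-tris(benzyloxy)phenyl formate (not isolated) | O=COc1cc(OCc2ccccc2)c(OCc2ccccc2)c(OCc2ccccc2)c1 | intermediate
3 | 3,4,5-tris(benzyloxy)phenol | Oc1cc(OCc2ccccc2)c(OCc2ccccc2)c(OCc2ccccc2)c1 | intermediate
4 | 2-bromo-3,4,5-tris(benzyloxy)phenol | Oc1cc(OCc2ccccc2)c(OCc2ccccc2)c(OCc2ccccc2)c1Br | intermediate
5 | [2-bromo-3,4,5-tris(benzyloxy)phenoxy]trimethylsilane (not isolated) | C[Si](C)(C)Oc1cc(OCc2ccccc2)c(OCc2ccccc2)c(OCc2ccccc2)c1Br | intermediate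
6 | lithium 3,4,5-tris(benzyloxy)-2-(trimethylsilyl)phenolate (not isolated) | [Li+].[O-]c1cc(OCc2ccccc2)c(OCc2ccccc2)c(OCc2ccccc2)c1[Si](C)(C)C | intermediate
7 | 3,4,5-tris(benzyloxy)-2-(trimethylsilyl)phenyl trifluoromethanesulfonate | C[Si](C)(C)c1c(OS(=O)(=O)C(F)(F)F)cc(OCc2ccccc2)c(OCc2ccccc2)c1OCc1ccccc1 | intermediate
8 | 4-[(4-methoxybenzyl)oxy]benzoic acid | COc1ccc(COc2ccc(C(=O)O)cc2)cc1 | starting material
9 | glycolic acid (2-hydroxyacetic acid) | OCC(=O)O | starting material
10 | 4-[(4-methoxybenzyl)oxy]benzoyl chloride (not isolated) | COc1ccc(COc2ccc(C(=O)Cl)cc2)cc1 | intermediate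
11 | 2-({4-[(4-methoxybenzyl)oxy]benzoyl}oxy)acetic acid | COc1ccc(COc2ccc(C(=O)OCC(=O)O)cc2)cc1 | intermediate
12 | 3,4,5-tris(benzyloxy)benzyne (1,2-didehydro-3,4,5-tris(benzyloxy)benzene; not isolated) | c1ccc(COC2=C(OCc3ccccc3)C(OCc3ccccc3)=CC#C2)cc1 | intermediate
13 | 2-oxo-2-[2,3,4-tris(benzyloxy)-6-hydroxyphenyl]ethyl 4-[(4-methoxybenzyl)oxy]benzoate (not isolated) | O=C(COC(=O)c1ccc(OCc2ccc(OC)cc2)cc1)c1c(O)cc(OCc2ccccc2)c(OCc2ccccc2)c1OCc1ccccc1 | intermediate
14 | rac-2-hydroxy-1-{4-[(4-methoxybenzyl)oxy]phenyl}-3-[2,3,4-tris(benzyloxy)-6-hydroxyphenyl]propane-1,3-dione (not isolated) | O=C(c1ccc(OCc2ccc(OC)cc2)cc1)C(O)C(=O)c1c(O)cc(OCc2ccccc2)c(OCc2ccccc2)c1OCc1ccccc1 | intermediate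
15 | 5,6,7-tris(benzyloxy)-3-hydroxy-2-{4-[(4-methoxybenzyl)oxy]phenyl}-4H-chromen-4-one | O=c1c(O)c(-c2ccc(OCc3ccc(OC)cc3)cc2)oc2cc(OCc3ccccc3)c(OCc3ccccc3)c(OCc3ccccc3)c12 | intermediate
16 | 5,6,7-tris(benzyloxy)-2-{4-[(4-methoxybenzyl)oxy]phenyl}-4-oxo-4H-chromen-3-yl 2,2,2-trichloroethyl sulfate | O=c1c(OS(=O)(=O)OCC(Cl)(Cl)Cl)c(-c2ccc(OCc3ccc(OC)cc3)cc2)oc2cc(OCc3ccccc3)c(OCc3ccccc3)c(OCc3ccccc3)c12 | intermediate
17 | ammonium 5,6,7-trihydroxy-2-(4-hydroxyphenyl)-4-oxo-4H-chromen-3-yl sulfate (not isolated) | [NH4+].O=c1c(OS(=O)(=O)[O-])c(-c2ccc(O)cc2)oc2cc(O)c(O)c(O)c12 | intermediate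
18 | 5,6,7-trihydroxy-2-(4-hydroxyphenyl)-4-oxo-4H-chromen-3-yl hydrogen sulfate | O=c1c(OS(=O)(=O)O)c(-c2ccc(O)cc2)oc2cc(O)c(O)c(O)c12 | target

**Step count and risks**

Total step count: 7. Longest linear sequence: 6 (steps 1, 2, 3, 5, 6, 7).

Steps most likely to fail:

Step 5 (aryne insertion and ring closure). The aryl anion may be protonated, by bifluoride or by the α-methylene group of the ester just formed, before it reaches the ester carbonyl, which would leave an aryl ester. The phenoxides formed may capture a second aryne. In the second stage the phenoxide may displace the aroyloxy group (five-membered ring) in place of accepting the acyl group. The fallback changes the acid partner and the way the C3 oxygen arrives. Silyl triflate 7 would be combined under the same fluoride conditions (CsF, THF, 125 °C) with 3-{4-[(4-methoxybenzyl)oxy]phenyl}prop-2-ynoic acid F2, an acid without α-hydrogens and without a second ester, made by lithiation (n-BuLi, THF, −78 °C) and carboxylation (CO2) of 1-ethynyl-4-[(4-methoxybenzyl)oxy]benzene F1, which is taken as purchasable. Insertion of the aryne into the acid C–O bond would give an ortho-hydroxyaryl ynone whose phenoxide adds 6-endo-dig to the alkyne, giving 5,6,7-tris(benzyloxy)-2-{4-[(4-methoxybenzyl)oxy]phenyl}-4H-chromen-4-one F3. F3 would be lithiated at C3 (LDA, THF, −78 °C), borylated (B(OMe)3) and oxidised (H2O2, AcOH) to flavonol 15, where the route is rejoined.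

Step 7 (reductive unmasking and proton exchange). Cleavage of the trichloroethyl group or of one ether may stay incomplete, and the sulfate monoester may be solvolysed during proton exchange or concentration. The fallback carries an unmasked sulfate salt. From 15, sulfation with the sulfur trioxide–trimethylamine complex (Me3N·SO3, Et3N, DMF, 60 °C) would give trimethylammonium 5,6,7-tris(benzyloxy)-2-{4-[(4-methoxybenzyl)oxy]phenyl}-4-oxo-4H-chromen-3-yl sulfate F4. Hydrogenolysis (H2, 1 atm, 10% Pd/C, THF/MeOH) would give trimethylammonium 5,6,7-trihydroxy-2-(4-hydroxyphenyl)-4-oxo-4H-chromen-3-yl sulfate F5, and the same cold resin exchange would lead to 18.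

Step 2 (monobromination). Bromination may go on to the second ortho position, or the very electron-rich phenol may be oxidised towards a quinone. The fallback replaces halogenation by directed ortho-metalation and bypasses steps 2 and 3. Phenol 3 would be converted with isopropyl isocyanate (Et3N, CH2Cl2) into 3,4,5-tris(benzyloxy)phenyl isopropylcarbamate F6. N-silylation in the flask (TBSOTf, TMEDA, Et2O), ortho-lithiation (n-BuLi, −78 °C) and quenching with TMSCl would give 3,4,5-tris(benzyloxy)-2-(trimethylsilyl)phenyl isopropylcarbamate F7. Cleavage of the carbamate (DBU, Et2NH, MeCN, 40 °C) and triflation of the phenolate in the same flask (PhNTf2) would give silyl triflate 7.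

Further compounds
F1 | step 5 | 1-ethynyl-4-[(4-methoxybenzyl)oxy]benzene | C#Cc1ccc(OCc2ccc(OC)cc2)cc1
F2 | step 5 | 3-{4-[(4-methoxybenzyl)oxy]phenyl}prop-2-ynoic acid | O=C(O)C#Cc1ccc(OCc2ccc(OC)cc2)cc1
F3 | step 5 | 5,6,7-tris(benzyloxy)-2-{4-[(4-methoxybenzyl)oxy]phenyl}-4H-chromen-4-one | O=c1cc(-c2ccc(OCc3ccc(OC)cc3)cc2)oc2cc(OCc3ccccc3)c(OCc3ccccc3)c(OCc3ccccc3)c12
F4 | step 7 | trimethylammonium 5,6,7-tris(benzyloxy)-2-{4-[(4-methoxybenzyl)oxy]phenyl}-4-oxo-4H-chromen-3-yl sulfate | C[NH+](C)C.O=c1c(OS(=O)(=O)[O-])c(-c2ccc(OCc3ccc(OC)cc3)cc2)oc2cc(OCc3ccccc3)c(OCc3ccccc3)c(OCc3ccccc3)c12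
F5 | step 7 | trimethylammonium 5,6,7-trihydroxy-2-(4-hydroxyphenyl)-4-oxo-4H-chromen-3-yl sulfate | C[NH+](C)C.O=c1c(OS(=O)(=O)[O-])c(-c2ccc(O)cc2)oc2cc(O)c(O)c(O)c12
F6 | step 2 | 3,4,5-tris(benzyloxy)phenyl isopropylcarbamate | CC(C)NC(=O)Oc1cc(OCc2ccccc2)c(OCc2ccccc2)c(OCc2ccccc2)c1
F7 | step 2 | 3,4,5-tris(benzyloxy)-2-(trimethylsilyl)phenyl isopropylcarbamate | CC(C)NC(=O)Oc1cc(OCc2ccccc2)c(OCc2ccccc2)c(OCc2ccccc2)c1[Si](C)(C)C
A1 | direct plan | 3,4,5-tris(benzyloxy)phenol | Oc1cc(OCc2ccccc2)c(OCc2ccccc2)c(OCc2ccccc2)c1
A2 | direct plan | 1-[2,3,4-tris(benzyloxy)-6-hydroxyphenyl]ethan-1-one | CC(=O)c1c(O)cc(OCc2ccccc2)c(OCc2ccccc2)c1OCc1ccccc1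
A3 | direct plan | 4-(benzyloxy)benzaldehyde | O=Cc1ccc(OCc2ccccc2)cc1
A4 | direct plan | (E)-3-[4-(benzyloxy)phenyl]-1-[2,3,4-tris(benzyloxy)-6-hydroxyphenyl]prop-2-en-1-one | O=C(/C=C/c1ccc(OCc2ccccc2)cc1)c1c(O)cc(OCc2ccccc2)c(OCc2ccccc2)c1OCc1ccccc1
A5 | direct plan | 5,6,7-tris(benzyloxy)-2-[4-(benzyloxy)phenyl]-3-hydroxy-4H-chromen-4-one | O=c1c(O)c(-c2ccc(OCc3ccccc3)cc2)oc2cc(OCc3ccccc3)c(OCc3ccccc3)c(OCc3ccccc3)c12
A6 | direct plan | sodium 5,6,7-tris(benzyloxy)-2-[4-(benzyloxy)phenyl]-4-oxo-4H-chromen-3-yl sulfate | O=c1c(OS(=O)(=O)[O-])c(-c2ccc(OCc3ccccc3)cc2)oc2cc(OCc3ccccc3)c(OCc3ccccc3)c(OCc3ccccc3)c12.[Na+]
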